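The numbers in the tables are calculated for substances that don't exist; noise was put on by code.

1. I keep the dawn flask at 0 °C and add no heat; this note says what it holds and where it is going.

| flask | Q | D | J | temperature | remark | time |
|---|---|---|---|---|---|---|
| dawn | 0.057 M | 0.103 M | 1.4 mM | 0 °C | the very flask that is asked about, followed so far |  |
| summer | 0.057 M | 0.103 M | 1.4 mM | 6 °C | run made earlier |  |
| flask | 0.057 M | 0.103 M | 1.4 mM | 0 °C |  | 6.0 h |

| run | time / h | Ty / % | Q / % |
|---|---|---|---|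
| dawn | 0.500 | 6 | 94 |
| dawn | 1.00 | 11 | 87 |
| dawn | 1.50 | 15 | 78 |
| dawn | 2.00 | 15 | 75 |
| dawn | 2.50 | 19 | 71 |
| dawn | 3.00 | 21 | 65 |
| dawn | 4.00 | 20 | 57 |
| summer | 0.500 | 13 | 84 |
| summer | 1.00 | 16 | 76 |
| summer | 1.50 | 17 | 62 |
| summer | 2.00 | 18 | 56 |
| summer | 2.50 | 22 | 51 |
| summer | 3.00 | 19 | 46 |
| summer | 4.00 | 17 | 36 |

(scatter of a reading: 1.5 percentage points)

- Saturday's: at 6.0 h raise the temperature by 20 K, then wait 2.0 h
- Monday's: at 6.0 h take out 90% of the Xa then present, then wait 2.0 h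
- Sunday's: at 6.0 h add D, 100% of the amount charged, then wait 2.0 h
- Friday's: change nothing and wait 2.0 h more

- additions leave the volume as it is
- the numbers in the tables scatter with a standard deviation of 1.5 percentage points
- a reading or a percentage of Ty counts all its forms, free or not

* Ty, in percent of the Q first charged, at 6.0 h
* the option that brings most further Ty ("none" if no option brings more than 2 percentage points) (Saturday's / Monday's / Sunday's / Friday's / none)
* Ty present, in percent of the Q first charged, after Saturday's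
* Ty present, in percent of the Q first charged, after Sunday's

2. In the dawn run Ty levels off while Q keeps falling, so I treat the flask as two first-order steps in series: Q to Ty, then Ty onward.

3. At 4.00 h the dawn run reads Ty over Q as 0.351, and I take this reading as my stall ratio: Ty over Q where Ty stops rising. In such a series it equals the half-life of Ty over that of Q, so equal half-lives, the symmetric zero of the scale, give a stall ratio of one.

4. Past the stall, Ty over Q climbs towards the tail ratio, s/(1 − s), here 0.541. Q extrapolates to 43.0% at 6.0 h, so I expect Ty somewhat under 23.3%, and slowly falling.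

5. The summer run at 6 °C tops near 22% against 21% at dawn, so those readings show no gain in Ty from warmth. Both runs hold the same charge of D, so the stall ratio is silent on Sunday's.

6. The forecast gives 19.5% now, 9% after Saturday's, 14% after Sunday's and none as best, saying “Extra D probably accelerates both steps”.

7. The flask gives:

    Ty → Uv (k = 1.00 × 10⁻⁴ s⁻¹, Ea = 94.0 kJ mol⁻¹)
    2 Z → X (k = 2.00 × 10⁸ M⁻¹ s⁻¹, Ea = 8.00 kJ mol⁻¹)
    Q + E → Xa + Z (k = 3800 M⁻¹ s⁻¹, Ea = 26.0 kJ mol⁻¹)
    Q + G → Gy + Z (k = 1.50 × 10⁵ M⁻¹ s⁻¹, Ea = 20.0 kJ mol⁻¹)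
    Ty ⇌ Jy (K = 0.360, k = 1.40 × 10⁻⁴ s⁻¹, Ea = 88.0 kJ mol⁻¹, ΔH = 2.00 kJ mol⁻¹)
    D + Ty ⇌ DTy, settled at all times (K = 8.90 M⁻¹, ΔH = −35.0 kJ mol⁻¹)
    D + Z ⇌ Ty + E (K = 1.40, k = 1100 M⁻¹ s⁻¹, Ea = 41.0 kJ mol⁻¹, ΔH = −27.0 kJ mol⁻¹)
    J → 2 G (k = 6.00 × 10⁻⁵ s⁻¹, Ea = 79.0 kJ mol⁻¹)
    (constants at 0 °C)

Ty stands at 23.1% at 6.0 h, and the best option is Sunday's, which reaches 34.4%, while Saturday's leaves 1.09% and Friday's changes Ty by −1.7 percentage points. Ty over Q in the dawn flask at 6.00 h is 0.507, close to the tail ratio. In the dawn flask free Ty has a half-life of 1.9 h by the turning into Uv alone, shorter than the 5.5 h of Q by the Q + E step at 2.19 h. The tail ratio, read at this charge of J, does not carry to the neighbour with 0.0035 M of J, where Ty over Q is 1.44, more than the tail ratio, with Q at 20.7%.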